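**Plan**

1. Numbering (iridoid): C1 acetal carbon, O2, C3=C4 enol ether, C5/C9 ring fusion, C6–C8 in cyclopentene ring B, C10 on C8, C11 on C4; ring A is the pyran.
2. Cuts: first the C1 ester (lactol + acid), then C5–C6 and C3–C4 together. The diene C3=C4–C5=C6 that runs across ring A and ring B is the footprint of an alkyne at C4≡C5 relaying two metatheses, which leads back to an acyclic dienyne (C6 vinyl, C9 alkynyl, C1 propenyl 2-nitrobenzyl acetal).
3. The dienyne is cut at C9–C5 (alkynylalane + C8/C9 epoxide), at C7–C8 (acrolein + α-metallated enoate from an ynoate) and at the C1 acetal (exchange).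
4. Forward: ynoate (C1, C9, C8, C10) + acrolein (C6, C7), epoxide, alkyne (C5, C4, C11), esters, mixed acetal; one metathesis cascade closes ring B (five-membered) first and ring A (six-membered) second; photolysis and C1 acylation finish.
5. Stereochemistry: C8 and C9 from a Sharpless kinetic-resolution epoxidation and invertive opening at C9; C7 from the same resolution after Mitsunobu inversion; C1 from the final anomeric acylation.

Key step: step 16

Remark: from compound 24 to lactol 29 the C1 centre is not controlled; both C1 epimers are carried together, each is written as the epimer that maps onto the target, and they converge in steps 17 and 19.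
Remark: the enol ether of the dienyne is a propenyl ether (made from an allyl group) and not a vinyl ether, so that the catalyst loads on the C6 vinyl group; the extra methyl group leaves as propene.

**Route**

Step 1
Reactants: 1 3,3-diethoxyprop-1-yne; 2 prop-2-en-1-ol (allyl alcohol)
Product: 3 3,3-bis(prop-2-enyloxy)prop-1-yne
Conditions: 2 (excess), TsOH·H2O (cat.), cyclohexane, reflux, EtOH distilled off
Reagents that add atoms: none
Why: Acid-catalysed transacetalisation, driven by removal of ethanol, swaps both ethoxy groups for allyloxy groups, one of which later becomes the enol-ether arm and the other the leaving group of the acetal exchange.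

Step 2
Reactants: 3 3,3-bis(prop-2-enyloxy)prop-1-yne
Product: 5 ethyl 4,4-bis(prop-2-enyloxy)but-2-ynoate, via lithium acetylide 4 (not isolated)
Conditions: n-BuLi, THF, −78 °C; then ClCO2Et, −78 to 0 °C
Reagents that add atoms: ethyl chloroformate, CCOC(=O)Cl
Why: C-acylation of a lithium acetylide with a chloroformate is a standard ynoate synthesis and supplies C10 (ester carbon), C8, C9 and C1.

Step 3
Reactants: 5 ethyl 4,4-bis(prop-2-enyloxy)but-2-ynoate; 6 acrolein
Product: 8 ethyl (2Z)-2-(1-hydroxyprop-2-enyl)-4,4-bis(prop-2-enyloxy)but-2-enoate (racemic), via vinylalane 7 (not isolated)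
Conditions: iBu2AlH, N-methylmorpholine N-oxide, THF, 0 °C; then 6, 0 °C to rt; aq. KNaC4H4O6
Reagents that add atoms: none
Why: Conjugate hydroalumination of the ynoate (vinylalumination, the reductive counterpart of a Morita–Baylis–Hillman reaction) puts hydride on C9 and aluminium on C8 in a syn sense, and the α-alumino enoate adds 1,2 to acrolein with retention, so the C7 carbinol ends cis to H9 and the ester carbon C10 cis to C1; C7 is formed racemic and is resolved in step 6.

Step 4
Reactants: 8 ethyl (2Z)-2-(1-hydroxyprop-2-enyl)-4,4-bis(prop-2-enyloxy)but-2-enoate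
Product: 9 (2E)-2-[2,2-bis(prop-2-enyloxy)ethylidene]pent-4-ene-1,3-diol (racemic)
Conditions: iBu2AlH (excess), CH2Cl2, −78 to −20 °C; aq. KNaC4H4O6
Reagents that add atoms: none
Why: 1,2-Reduction of the conjugated ester by iBu2AlH at low temperature gives the allylic alcohol at C10 without touching the acetal or the isolated alkenes.

Step 5
Reactants: 9 (2E)-2-[2,2-bis(prop-2-enyloxy)ethylidene]pent-4-ene-1,3-diol
Product: 10 (2E)-2-[2,2-bis(prop-2-enyloxy)ethylidene]-1-(tert-butyldimethylsilyloxy)pent-4-en-3-ol (racemic)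
Conditions: tBuMe2SiCl (1 equiv), imidazole, CH2Cl2, −20 °C
Reagents that add atoms: tert-butyldimethylsilyl chloride, CC(C)(C)[Si](C)(C)Cl
Why: Silylation with one equivalent of a bulky silyl chloride at low temperature is selective for the primary C10 hydroxyl over the secondary bis-allylic C7 hydroxyl, which must stay free to direct the epoxidation.

Step 6
Reactants: 10 (2E)-2-[2,2-bis(prop-2-enyloxy)ethylidene]-1-(tert-butyldimethylsilyloxy)pent-4-en-3-ol (racemic)
Product: 11 (1S)-1-{(2S,3R)-3-[bis(prop-2-enyloxy)methyl]-2-[(tert-butyldimethylsilyloxy)methyl]oxiran-2-yl}prop-2-en-1-ol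
Conditions: Ti(OiPr)4 (15 mol%), L-(+)-diisopropyl tartrate (20 mol%), tBuOOH (0.55 equiv), 4 Å MS, CH2Cl2, −20 °C
Reagents that add atoms: tert-butyl hydroperoxide, CC(C)(C)OO
Why: Sharpless kinetic-resolution epoxidation, in which L-(+)-tartrate makes the (7S)-enantiomer of 10 the fast one and epoxidises its trisubstituted C8=C9 bond from the face that gives 8S,9R with the usual erythro relation to the C7 hydroxyl, while (7R)-10 (at most half of the material) and the vinyl and allyl alkenes are left; C8 and C9 are thus set by the reagent.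

Step 7
Reactants: 11 (7S,8S,9R)-epoxy alcohol; 12 4-nitrobenzoic acid
Product: 13 (1R)-1-{(2S,3R)-3-[bis(prop-2-enyloxy)methyl]-2-[(tert-butyldimethylsilyloxy)methyl]oxiran-2-yl}prop-2-enyl 4-nitrobenzoate
Conditions: PPh3, DIAD, toluene, 0 °C to rt
Reagents that add atoms: none
Why: Mitsunobu esterification displaces the activated C7 oxygen in an SN2 sense with inversion, turning the erythro (7S) epoxy alcohol into the threo (7R) ester that the target requires, as is established for vinyl-substituted epoxy carbinols; the acidic 4-nitrobenzoic acid is chosen because the carbinol is hindered.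

Step 8
Reactants: 13 (7R,8S,9R)-epoxy 4-nitrobenzoate
Product: 14 (1R)-1-{(2S,3R)-3-[bis(prop-2-enyloxy)methyl]-2-[(tert-butyldimethylsilyloxy)methyl]oxiran-2-yl}prop-2-en-1-ol
Conditions: K2CO3 (cat.), MeOH, 0 °C
Reagents that add atoms: none
Why: Carbonate-catalysed methanolysis (transesterification) of the electron-poor aryl ester is fast at 0 °C, conditions under which the epoxy alcohol should not undergo Payne rearrangement and the silyl ether and acetal are stable.

Step 9
Reactants: 14 (7R,8S,9R)-epoxy alcohol; 15 tert-butyl(diphenyl)(prop-2-ynyloxy)silane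
Product: 18 (3R,4S,5S)-5-[bis(prop-2-enyloxy)methyl]-4-[(tert-butyldimethylsilyloxy)methyl]-8-(tert-butyldiphenylsilyloxy)oct-1-en-6-yne-3,4-diol, via lithium acetylide 16 (not isolated), via diethylalkynylalane 17 (not isolated)
Conditions: 15, n-BuLi, toluene, 0 °C; Et2AlCl; then 14, 0 °C to rt; aq. KNaC4H4O6
Reagents that add atoms: none
Why: Alkynylalane opening of a 2,3-epoxy alcohol, in which the C7 aluminium alkoxide anchors the reagent and the alkynyl group attacks C9 (the epoxide carbon remote from the carbinol and the only one that is not quaternary) with inversion, giving the 8S tertiary alcohol and the 9S propargylic centre anti to it.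

Step 10
Reactants: 18 (7R,8S,9S)-diol with C10 silyl ether
Product: 19 (3R,4S,5S)-5-[bis(prop-2-enyloxy)methyl]-8-(tert-butyldiphenylsilyloxy)-4-(hydroxymethyl)oct-1-en-6-yne-3,4-diol
Conditions: HF·pyridine, pyridine, THF, 0 °C
Reagents that add atoms: none
Why: Buffered HF·pyridine cleaves the primary tert-butyldimethylsilyl ether much faster than the tert-butyldiphenylsilyl ether, freeing the C10 hydroxyl while the acetal and the alkyne survive.

Step 11
Reactants: 19 (7R,8S,9S)-triol
Product: 20 (3R,4S,5S)-5-[bis(prop-2-enyloxy)methyl]-8-(tert-butyldiphenylsilyloxy)-4-hydroxy-4-[(3-methylbutanoyloxy)methyl]oct-1-en-6-yn-3-yl 3-methylbutanoate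
Conditions: 3-methylbutanoyl chloride (2.4 equiv), pyridine, DMAP (cat.), CH2Cl2, 0 °C
Reagents that add atoms: 3-methylbutanoyl chloride, CC(C)CC(=O)Cl
Why: Pyridine/DMAP acylation esterifies the primary C10 and the secondary C7 hydroxyls, whereas the hindered tertiary C8 hydroxyl stays free, as it is in the target.

Step 12
Reactants: 20 bis(3-methylbutanoate) with C1 bis(allyl) acetal; 21 (2-nitrophenyl)methanol
Product: 24 dienyne with C1 allyl 2-nitrobenzyl mixed acetal (C8 triethylsilyl ether and C11 tert-butyldiphenylsilyl ether), via silyl ether 22 (not isolated), via collidinium triflate 23 (not isolated)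
Conditions: Et3SiOTf (3 equiv), 2,4,6-collidine, CH2Cl2, 0 °C; then 21, 0 °C to rt
Reagents that add atoms: triethylsilyl trifluoromethanesulfonate, CC[Si](CC)(CC)OS(=O)(=O)C(F)(F)F
Why: Silyl triflate/collidine activation of an acetal is a known route to mixed acetals, in which the reagent first silylates the C8 hydroxyl, then ionises one allyloxy group to an N-(α-alkoxyalkyl)collidinium salt that the added alcohol displaces under non-acidic conditions that spare the esters, the alkyne and C9; C1 is formed without control, which is immaterial because it is reset in step 19.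

Step 13
Reactants: 24 mixed acetal (C8 and C11 silyl ethers)
Product: 25 dienyne with C1 allyl 2-nitrobenzyl mixed acetal and free C8 and C11 hydroxyls
Conditions: Bu4NF, AcOH (1:1), THF, 0 °C to rt
Reagents that add atoms: none
Why: Fluoride cleaves the tertiary triethylsilyl and the primary tert-butyldiphenylsilyl ethers in one operation, and the acetic acid buffer suppresses acyl migration to the C8 alkoxide.

Step 14
Reactants: 25 C8,C11-diol
Product: 26 dienyne with C11 acetate and C1 allyl 2-nitrobenzyl mixed acetal
Conditions: Ac2O, pyridine, CH2Cl2, 0 °C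
Reagents that add atoms: acetic anhydride, CC(=O)OC(C)=O
Why: Acetylation in pyridine without stronger activation is selective for the primary propargylic C11 hydroxyl over the tertiary C8 hydroxyl.

Step 15
Reactants: 26 allyl 2-nitrobenzyl acetal
Product: 27 acyclic dienyne with C6 vinyl group, C9 alkynyl group and C1 (E)-prop-1-enyl 2-nitrobenzyl mixed acetal
Conditions: [Ir(cod)(PMePh2)2]PF6 (5 mol%, activated with H2, then Ar), THF, rt
Reagents that add atoms: none
Why: Cationic iridium hydride catalysed 1,3-hydrogen shift converts the allyl acetal into the (E)-prop-1-enyl acetal, the isomerisation used to unmask allyl glycosides; oxygen-assisted coordination should make the allyl ether react before the hindered C6 vinyl group, and hydrogen is purged after activation so that alkenes, alkyne and nitro group are not reduced.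

Step 16
Reactants: 27 acyclic dienyne
Product: 28 (6R,7S,7aS)-4-(acetyloxymethyl)-7-hydroxy-6-(3-methylbutanoyloxy)-7-[(3-methylbutanoyloxy)methyl]-1-[(2-nitrophenyl)methoxy]-1,6,7,7a-tetrahydrocyclopenta[c]pyran
Conditions: second-generation Grubbs catalyst RuCl2(=CHPh)(H2IMes)(PCy3) (10 mol%), toluene (0.002 M), 80 °C, Ar sparge
Reagents that add atoms: none
Why: The benzylidene exchanges onto the only monosubstituted alkene, the C6 vinyl group; the C6 alkylidene adds across the C4≡C5 alkyne in the exo sense of a 1,6-enyne, which closes five-membered ring B with the C5=C6 bond and leaves a ruthenium alkylidene on C4, and this vinylcarbene then undergoes ring-closing metathesis with the propenyl ether of the C1 acetal, closing six-membered ring A with the C3=C4 bond and expelling propene. The closest known reactions are ruthenium-catalysed tandem dienyne ring-closing metathesis to fused bicyclic 1,3-dienes and ring-closing metathesis onto enol ethers. No stereocentre is formed, C7, C8 and C9 are untouched, and both C1 epimers of 27 should cyclise. The selectivity that matters is the site of initiation: both alkenes sit three atoms from the alkyne, so a carbene started on the acetal arm would close a five-membered oxygen ring and lead to a different bicycle. The enol ether is therefore 1,2-disubstituted, which slows loading there and the formation of a sluggish alkoxycarbene, while it still serves as the terminating alkene. High dilution and loss of propene favour ring closure over cross-metathesis, and the tertiary alcohol, the esters and the nitroarene are tolerated by this catalyst.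

Step 17
Reactants: 28 1-O-(2-nitrobenzyl) bicyclic diene
Product: 29 (6R,7S,7aS)-4-(acetyloxymethyl)-6-(3-methylbutanoyloxy)-7-[(3-methylbutanoyloxy)methyl]-1,6,7,7a-tetrahydrocyclopenta[c]pyran-1,7-diol (lactol)
Conditions: hν (365 nm), degassed MeCN, 10 °C
Reagents that add atoms: none
Why: Photolysis of the 2-nitrobenzyl acetal (intramolecular hydrogen abstraction by the excited nitro group, aci-nitro rearrangement and fragmentation to 2-nitrosobenzaldehyde) frees the C1 hemiacetal under neutral conditions at a wavelength the dienol ether does not absorb, and both C1 epimers give the same equilibrating lactol.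

Step 18
Reactants: 30 3-hydroxy-3-methylbutanoic acid
Product: 31 3-acetyloxy-3-methylbutanoic acid
Conditions: Ac2O, Et3N, DMAP (cat.), CH2Cl2, rt; then aq. NaHCO3, then acidification
Reagents that add atoms: acetic anhydride, CC(=O)OC(C)=O
Why: DMAP-catalysed acyl transfer acetylates the tertiary hydroxyl, and the mixed anhydride formed at the carboxyl group is hydrolysed on aqueous work-up.

Step 19
Reactants: 29 lactol; 31 3-acetyloxy-3-methylbutanoic acid
Product: 33 [(1S,6R,7S,7aS)-4-(acetyloxymethyl)-7-hydroxy-6-(3-methylbutanoyloxy)-7-[(3-methylbutanoyloxy)methyl]-1,6,7,7a-tetrahydrocyclopenta[c]pyran-1-yl] 3-acetyloxy-3-methylbutanoate, via symmetric anhydride 32 (not isolated)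
Conditions: 31 (2.4 equiv), DCC (1.2 equiv), CH2Cl2, 0 °C; then 29, DMAP, −20 to 0 °C
Reagents that add atoms: none
Why: DMAP-catalysed O-acylation of the lactol by the symmetric anhydride formed in the flask, in which the anomers interconvert and the more nucleophilic, less hindered equatorial hemiacetal oxygen trans to the C9–C8 bond should be acylated preferentially, setting C1 as in the target (H1 and H9 trans).

**Compound list**

1 | 3,3-diethoxyprop-1-yne | CCOC(OCC)C#C | starting material
2 | prop-2-en-1-ol (allyl alcohol) | C=CCO | starting material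
3 | 3,3-bis(prop-2-enyloxy)prop-1-yne | C=CCOC(OCC=C)C#C | intermediate
4 | lithium acetylide of 3 (not isolated) | [Li]C#CC(OCC=C)OCC=C | intermediate
5 | ethyl 4,4-bis(prop-2-enyloxy)but-2-ynoate | CCOC(=O)C#CC(OCC=C)OCC=C | intermediate
6 | acrolein (prop-2-enal) | C=CC=O | starting material
7 | diisobutyl[1-(ethoxycarbonyl)-3,3-bis(prop-2-enyloxy)prop-1-enyl]alane, Al cis to H9 (not isolated) | CCOC(=O)/C([Al](CC(C)C)CC(C)C)=C\C(OCC=C)OCC=C | intermediate
8 | ethyl (2Z)-2-(1-hydroxyprop-2-enyl)-4,4-bis(prop-2-enyloxy)but-2-enoate, racemic at C7 | C=CC(O)/C(C(=O)OCC)=C/C(OCC=C)OCC=C | intermediate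
9 | (2E)-2-[2,2-bis(prop-2-enyloxy)ethylidene]pent-4-ene-1,3-diol, racemic at C7 | C=CC(O)/C(CO)=C/C(OCC=C)OCC=C | intermediate
10 | (2E)-2-[2,2-bis(prop-2-enyloxy)ethylidene]-1-(tert-butyldimethylsilyloxy)pent-4-en-3-ol, racemic at C7 | C=CC(O)/C(CO[Si](C)(C)C(C)(C)C)=C/C(OCC=C)OCC=C | intermediate
11 | (1S)-1-{(2S,3R)-3-[bis(prop-2-enyloxy)methyl]-2-[(tert-butyldimethylsilyloxy)methyl]oxiran-2-yl}prop-2-en-1-ol (7S,8S,9R) | C=C[C@H](O)[C@]1(CO[Si](C)(C)C(C)(C)C)O[C@H]1C(OCC=C)OCC=C | intermediate
12 | 4-nitrobenzoic acid | OC(=O)c1ccc(cc1)[N+](=O)[O-] | starting material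
13 | (1R)-1-{(2S,3R)-3-[bis(prop-2-enyloxy)methyl]-2-[(tert-butyldimethylsilyloxy)methyl]oxiran-2-yl}prop-2-enyl 4-nitrobenzoate (7R,8S,9R) | C=C[C@@H](OC(=O)c2ccc(cc2)[N+](=O)[O-])[C@]1(CO[Si](C)(C)C(C)(C)C)O[C@H]1C(OCC=C)OCC=C | intermediate
14 | (1R)-1-{(2S,3R)-3-[bis(prop-2-enyloxy)methyl]-2-[(tert-butyldimethylsilyloxy)methyl]oxiran-2-yl}prop-2-en-1-ol (7R,8S,9R) | C=C[C@@H](O)[C@]1(CO[Si](C)(C)C(C)(C)C)O[C@H]1C(OCC=C)OCC=C | intermediate
15 | tert-butyl(diphenyl)(prop-2-ynyloxy)silane | C#CCO[Si](c1ccccc1)(c1ccccc1)C(C)(C)C | starting material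
16 | lithium acetylide of 15 (not isolated) | [Li]C#CCO[Si](c1ccccc1)(c1ccccc1)C(C)(C)C | intermediate
17 | diethyl[3-(tert-butyldiphenylsilyloxy)prop-1-ynyl]alane (not isolated) | CC[Al](CC)C#CCO[Si](c1ccccc1)(c1ccccc1)C(C)(C)C | intermediate
18 | (3R,4S,5S)-5-[bis(prop-2-enyloxy)methyl]-4-[(tert-butyldimethylsilyloxy)methyl]-8-(tert-butyldiphenylsilyloxy)oct-1-en-6-yne-3,4-diol (7R,8S,9S) | C=C[C@@H](O)[C@@](O)(CO[Si](C)(C)C(C)(C)C)[C@H](C#CCO[Si](c1ccccc1)(c1ccccc1)C(C)(C)C)C(OCC=C)OCC=C | intermediate
19 | (3R,4S,5S)-5-[bis(prop-2-enyloxy)methyl]-8-(tert-butyldiphenylsilyloxy)-4-(hydroxymethyl)oct-1-en-6-yne-3,4-diol | C=C[C@@H](O)[C@@](O)(CO)[C@H](C#CCO[Si](c1ccccc1)(c1ccccc1)C(C)(C)C)C(OCC=C)OCC=C | intermediate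
20 | (3R,4S,5S)-5-[bis(prop-2-enyloxy)methyl]-8-(tert-butyldiphenylsilyloxy)-4-hydroxy-4-[(3-methylbutanoyloxy)methyl]oct-1-en-6-yn-3-yl 3-methylbutanoate | C=C[C@@H](OC(=O)CC(C)C)[C@@](O)(COC(=O)CC(C)C)[C@H](C#CCO[Si](c1ccccc1)(c1ccccc1)C(C)(C)C)C(OCC=C)OCC=C | intermediate
21 | (2-nitrophenyl)methanol (2-nitrobenzyl alcohol) | OCc1ccccc1[N+](=O)[O-] | starting material
22 | C8 triethylsilyl ether of 20 (not isolated) | C=C[C@@H](OC(=O)CC(C)C)[C@@](O[Si](CC)(CC)CC)(COC(=O)CC(C)C)[C@H](C#CCO[Si](c1ccccc1)(c1ccccc1)C(C)(C)C)C(OCC=C)OCC=C | intermediate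
23 | 2,4,6-trimethylpyridinium salt of 22 at C1 after loss of one allyloxy group, triflate, both C1 epimers (not isolated) | C=C[C@@H](OC(=O)CC(C)C)[C@@](O[Si](CC)(CC)CC)(COC(=O)CC(C)C)[C@H](C#CCO[Si](c1ccccc1)(c1ccccc1)C(C)(C)C)C(OCC=C)[n+]1c(C)cc(C)cc1C.[O-]S(=O)(=O)C(F)(F)F | intermediate
24 | (7R,8S,9S)-dienyne with C1 allyl 2-nitrobenzyl mixed acetal, C8 triethylsilyl ether, C11 tert-butyldiphenylsilyl ether, C7 and C10 3-methylbutanoates; C1 epimers | C=C[C@@H](OC(=O)CC(C)C)[C@@](O[Si](CC)(CC)CC)(COC(=O)CC(C)C)[C@H](C#CCO[Si](c1ccccc1)(c1ccccc1)C(C)(C)C)[C@@H](OCC=C)OCc1ccccc1[N+](=O)[O-] | intermediate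
25 | (7R,8S,9S)-dienyne with C1 allyl 2-nitrobenzyl mixed acetal, free C8 and C11 hydroxyls, C7 and C10 3-methylbutanoates; C1 epimers | C=C[C@@H](OC(=O)CC(C)C)[C@@](O)(COC(=O)CC(C)C)[C@H](C#CCO)[C@@H](OCC=C)OCc1ccccc1[N+](=O)[O-] | intermediate
26 | (7R,8S,9S)-dienyne with C1 allyl 2-nitrobenzyl mixed acetal, C11 acetate, C8 hydroxyl, C7 and C10 3-methylbutanoates; C1 epimers | C=C[C@@H](OC(=O)CC(C)C)[C@@](O)(COC(=O)CC(C)C)[C@H](C#CCOC(C)=O)[C@@H](OCC=C)OCc1ccccc1[N+](=O)[O-] | intermediate
27 | (7R,8S,9S)-dienyne with C6 vinyl, C9 (3-acetyloxyprop-1-ynyl), C1 (E)-prop-1-enyl 2-nitrobenzyl mixed acetal, C8 hydroxyl, C7 and C10 3-methylbutanoates; C1 epimers | CC(=O)OCC#C[C@H]([C@@H](O/C=C/C)OCc1ccccc1[N+](=O)[O-])[C@](O)(COC(=O)CC(C)C)[C@@H](C=C)OC(=O)CC(C)C | intermediate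
28 | (6R,7S,7aS)-4-(acetyloxymethyl)-7-hydroxy-6-(3-methylbutanoyloxy)-7-[(3-methylbutanoyloxy)methyl]-1-[(2-nitrophenyl)methoxy]-1,6,7,7a-tetrahydrocyclopenta[c]pyran; C1 epimers, drawn with H1 and H7a trans | CC(=O)OCC1=CO[C@@H](OCc3ccccc3[N+](=O)[O-])[C@H]2C1=C[C@@H](OC(=O)CC(C)C)[C@@]2(O)COC(=O)CC(C)C | intermediate
29 | (6R,7S,7aS)-4-(acetyloxymethyl)-6-(3-methylbutanoyloxy)-7-[(3-methylbutanoyloxy)methyl]-1,6,7,7a-tetrahydrocyclopenta[c]pyran-1,7-diol; anomers, drawn with H1 and H7a trans | CC(=O)OCC1=CO[C@@H](O)[C@H]2C1=C[C@@H](OC(=O)CC(C)C)[C@@]2(O)COC(=O)CC(C)C | intermediate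
30 | 3-hydroxy-3-methylbutanoic acid | CC(C)(O)CC(=O)O | starting material
31 | 3-acetyloxy-3-methylbutanoic acid | CC(=O)OC(C)(C)CC(=O)O | intermediate
32 | 3-acetyloxy-3-methylbutanoic anhydride (not isolated) | CC(=O)OC(C)(C)CC(=O)OC(=O)CC(C)(C)OC(C)=O | intermediate
33 | [(1S,6R,7S,7aS)-4-(acetyloxymethyl)-7-hydroxy-6-(3-methylbutanoyloxy)-7-[(3-methylbutanoyloxy)methyl]-1,6,7,7a-tetrahydrocyclopenta[c]pyran-1-yl] 3-acetyloxy-3-methylbutanoate | CC(=O)OCC1=CO[C@@H](OC(=O)CC(C)(C)OC(C)=O)[C@H]2C1=C[C@@H](OC(=O)CC(C)C)[C@@]2(O)COC(=O)CC(C)C | target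

**Step count and risks**

Total steps: 19. Longest linear sequence: 18 (steps 1–17 and 19; step 18 prepares the side-chain acid).

The three steps most likely to fail:

Step 16 (key step). The ruthenium carbene may load on the enol-ether arm instead of the C6 vinyl group. The alkoxycarbene formed there could either arrest the catalyst or close a five-membered oxygen ring and give a different bicycle. The C4 alkylidene may also be consumed by cross-metathesis before it closes ring A. The fallback splits the cascade into two separate ring closures and sets out from 27. Enyne ring closure under ethylene (1 atm, second-generation Grubbs catalyst, CH2Cl2, rt) should close ring B only: at this temperature an alkoxycarbene is expected to be inert, and ethylene caps the C4 alkylidene as a methylene group, giving the ring-B triene F1. A separate diene/enol-ether ring-closing metathesis of the triene F1 (RuCl2(=CH-C6H4-2-OiPr)(H2IMes), toluene, 80 °C) can then form only the six-membered ring A, whichever alkene is loaded. The route is rejoined at 28.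

Step 9. The alane may fail to open the epoxide because C9 is deactivated by the neighbouring acetal, or it may attack the acetal carbon or C8 instead. The fallback replaces chelate-directed delivery by external Lewis-acid activation and sets out from 14. The C7 hydroxyl is capped (Et3SiCl, imidazole) to give the triethylsilyl ether F2. Yamaguchi–Hirao alkynylation with lithium acetylide 16 and BF3·OEt2 (THF, −78 °C) then attacks the only non-quaternary epoxide carbon with inversion and gives the silyl-protected alkynyl carbinol F3. HF·pyridine under the conditions of step 10 removes the triethylsilyl and tert-butyldimethylsilyl groups together, and the route is rejoined at 19.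

Step 19. The free lactol may ring-open to an enol aldehyde and decompose under base, or it may be acylated without selectivity at C1. The fallback makes C1 the electrophile and sets out from 29. Treatment with Cl3CCN and catalytic DBU (CH2Cl2, 0 °C) should give the axial, anomerically favoured trichloroacetimidate F4. Acid 31 alone (CH2Cl2, rt, no promoter) then protonates the imidate and displaces it with inversion, the established way from trichloroacetimidates to anomeric esters. The route is rejoined at 33.

**Further compounds**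

F1 | step 16 | ring-B triene: cyclopentene (C5=C6) with a 3-acetyloxyprop-1-en-2-yl group on C5 and the propenyl 2-nitrobenzyl acetal on C9 | C=C(COC(C)=O)C1=C[C@@H](OC(=O)CC(C)C)[C@@](O)(COC(=O)CC(C)C)[C@H]1[C@@H](O/C=C/C)OCc2ccccc2[N+](=O)[O-]
F2 | step 9 | C7 triethylsilyl ether of epoxy alcohol 14 | C=C[C@@H](O[Si](CC)(CC)CC)[C@]1(CO[Si](C)(C)C(C)(C)C)O[C@H]1C(OCC=C)OCC=C
F3 | step 9 | C7 triethylsilyl ether of diol 18 | C=C[C@@H](O[Si](CC)(CC)CC)[C@@](O)(CO[Si](C)(C)C(C)(C)C)[C@H](C#CCO[Si](c1ccccc1)(c1ccccc1)C(C)(C)C)C(OCC=C)OCC=C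
F4 | step 19 | C1 trichloroacetimidate of lactol 29, H1 and H7a cis | CC(=O)OCC1=CO[C@H](OC(=N)C(Cl)(Cl)Cl)[C@H]2C1=C[C@@H](OC(=O)CC(C)C)[C@@]2(O)COC(=O)CC(C)C
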